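## Retrosynthetic overview

1. Lettering: ring A is the benzo ring of the dihydrobenzofuran, ring B its oxygen ring (O1, C2, C3, C3a, C7a), ring C the phenol ring on C3, ring D the allylphenol ring on ring C, ring E the 4-allylphenoxy ring on C6. The plan rests on the O1–C2(CH2OH)–C3(ring C) unit of ring B: the adjacent carbons C2 and C3 carry the ring A oxygen and ring C, and their hydrogens are cis.
2. The cis-(2R,3S) centres come from syn addition of H2 to the C2=C3 bond of a flat benzofuran. The three allyl groups travel as aryl chlorides until after that hydrogenation, then enter by a threefold Stille coupling; one acid step removes four MOM groups and the TBS group.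
3. The flat benzofuran is cut at O1–C2 and at C3–C1' of ring C in one operation, giving a ring A ortho-alkynylphenol and a ring C/ring D biaryl iodide (palladium-catalysed cyclisation–arylation). Ring B is the only ring made in the route, and it is made here.
4. The alkynylphenol comes from Sonogashira coupling of an iodide placed by carbonate-directed magnesiation between O and Cl. Its three differentiated oxygens derive from 3-bromo-5-chlorosalicylaldehyde (OH to OMOM, Br to OAr by Ullmann coupling, CHO to OH by Baeyer–Villiger oxidation).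
5. The biaryl iodide comes from Suzuki coupling of 2-bromo-4-chlorophenol with 2-hydroxyphenylboronic acid, para-iodination and MOM protection.

Key step: step 11

Remark (assumption): the sense of induction of the chiral iridium catalyst in step 12 cannot be predicted for this substrate; it is assumed that one antipode of the ligand delivers H2 to the C2-Si/C3-Re face, and that antipode would be fixed by a test hydrogenation.

## Route

Step 1
Reactants: 1 3-bromo-5-chloro-2-hydroxybenzaldehyde
Product: 2 3-bromo-5-chloro-2-(methoxymethoxy)benzaldehyde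
Conditions: NaH, DMF, 0 °C; MOMCl, 0 °C to rt
Reagents that add atoms: chloromethyl methyl ether (MOMCl), COCCl
Why: Williamson-type O-alkylation of the fully deprotonated, chelated salicylaldehyde phenol should give the MOM ether, which later tolerates copper, magnesium amide and palladium chemistry and falls off with acid at the end.

Step 2
Reactants: 2 3-bromo-5-chloro-2-(methoxymethoxy)benzaldehyde; 3 4-chlorophenol
Product: 4 5-chloro-3-(4-chlorophenoxy)-2-(methoxymethoxy)benzaldehyde
Conditions: CuI (10 mol%), picolinic acid (20 mol%), K3PO4, DMSO, 90 °C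
Reagents that add atoms: none
Why: Ullmann-type copper-catalysed diaryl ether coupling should engage only the C–Br bond, the aryl chlorides being inert to this catalyst and the non-enolisable aldehyde being a spectator.

Step 3
Reactants: 4 5-chloro-3-(4-chlorophenoxy)-2-(methoxymethoxy)benzaldehyde
Product: 6 5-chloro-3-(4-chlorophenoxy)-2-(methoxymethoxy)phenol, via aryl formate 5 (not isolated)
Conditions: mCPBA, CH2Cl2, 0 °C to rt; then Et3N (cat.), MeOH, rt
Reagents that add atoms: meta-chloroperoxybenzoic acid (mCPBA), OOC(=O)c1cccc(Cl)c1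
Why: Baeyer–Villiger oxidation of an ortho-alkoxybenzaldehyde proceeds by aryl migration to the formate, whose methanolysis should leave the one free phenol among three differentiated oxygens.

Step 4
Reactants: 6 5-chloro-3-(4-chlorophenoxy)-2-(methoxymethoxy)phenol
Product: 7 tert-butyl 5-chloro-3-(4-chlorophenoxy)-2-(methoxymethoxy)phenyl carbonate
Conditions: Boc2O, DMAP (cat.), CH2Cl2, rt
Reagents that add atoms: di-tert-butyl dicarbonate (Boc2O), CC(C)(C)OC(=O)OC(=O)OC(C)(C)C
Why: DMAP-catalysed O-acylation should give the aryl tert-butyl carbonate, which serves as protecting group and as directing group for the next step.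

Step 5
Reactants: 7 tert-butyl 5-chloro-3-(4-chlorophenoxy)-2-(methoxymethoxy)phenyl carbonate
Product: 9 tert-butyl 3-chloro-5-(4-chlorophenoxy)-2-iodo-6-(methoxymethoxy)phenyl carbonate, via arylmagnesium chloride 8 (not isolated)
Conditions: TMPMgCl·LiCl, THF, 0 °C; then I2, THF, −20 °C to rt
Reagents that add atoms: iodine, II
Why: Directed ortho-magnesiation with the Knochel–Hauser base should occur at the only hydrogen ortho to the coordinating carbonate, which is further acidified by the neighbouring chlorine, and the arylmagnesium (stable to loss of chloride at 0 °C) is trapped by iodine.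

Step 6
Reactants: 9 tert-butyl 3-chloro-5-(4-chlorophenoxy)-2-iodo-6-(methoxymethoxy)phenyl carbonate; 10 tert-butyldimethyl(prop-2-yn-1-yloxy)silane
Product: 11 tert-butyl 2-[3-(tert-butyldimethylsilyloxy)prop-1-yn-1-yl]-3-chloro-5-(4-chlorophenoxy)-6-(methoxymethoxy)phenyl carbonate
Conditions: PdCl2(PPh3)2 (3 mol%), CuI (5 mol%), Et3N, THF, 45 °C
Reagents that add atoms: none
Why: Sonogashira coupling should take place at the C–I bond only, and the carbonate on the ortho oxygen prevents premature copper- or palladium-mediated closure to a 3-unsubstituted benzofuran.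

Step 7
Reactants: 11 tert-butyl 2-[3-(tert-butyldimethylsilyloxy)prop-1-yn-1-yl]-3-chloro-5-(4-chlorophenoxy)-6-(methoxymethoxy)phenyl carbonate
Product: 12 2-[3-(tert-butyldimethylsilyloxy)prop-1-yn-1-yl]-3-chloro-5-(4-chlorophenoxy)-6-(methoxymethoxy)phenol
Conditions: K2CO3, MeOH, 0 °C to rt
Reagents that add atoms: none
Why: Base-mediated methanolysis (transesterification) of the aryl carbonate should free the phenol while the alkyl silyl ether and the MOM ether stay, and at room temperature the phenoxide should not yet add to the alkyne.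

Step 8
Reactants: 13 2-bromo-4-chlorophenol; 14 2-hydroxyphenylboronic acid
Product: 15 5-chlorobiphenyl-2,2'-diol
Conditions: Pd(PPh3)4 (3 mol%), Na2CO3 (2 M aq), DME, 85 °C
Reagents that add atoms: none
Why: Suzuki–Miyaura coupling with the triphenylphosphine catalyst should join the rings at C–Br and leave C–Cl, free phenols being tolerated in aqueous carbonate.

Step 9
Reactants: 15 5-chlorobiphenyl-2,2'-diol
Product: 16 5-chloro-5'-iodobiphenyl-2,2'-diol
Conditions: NIS (1.0 equiv), TsOH·H2O (10 mol%), MeCN, 0 °C
Reagents that add atoms: N-iodosuccinimide, O=C1CCC(=O)N1I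
Why: Electrophilic aromatic iodination should go para to the hydroxyl of the non-chlorinated ring, the most activated open position, because the para position of the other ring is blocked by chlorine and that ring is deactivated.

Step 10
Reactants: 16 5-chloro-5'-iodobiphenyl-2,2'-diol
Product: 17 5-chloro-5'-iodo-2,2'-bis(methoxymethoxy)biphenyl
Conditions: NaH, DMF, 0 °C; MOMCl, 0 °C to rt
Reagents that add atoms: chloromethyl methyl ether (MOMCl), COCCl
Why: Twofold Williamson-type O-alkylation of the bis-phenoxide should give the bis-MOM ether, so that only the ring A phenol is free in the key step.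

Step 11
Reactants: 12 2-[3-(tert-butyldimethylsilyloxy)prop-1-yn-1-yl]-3-chloro-5-(4-chlorophenoxy)-6-(methoxymethoxy)phenol; 17 5-chloro-5'-iodo-2,2'-bis(methoxymethoxy)biphenyl
Product: 18 tert-butyl{[4-chloro-3-[5'-chloro-2',6-bis(methoxymethoxy)biphenyl-3-yl]-6-(4-chlorophenoxy)-7-(methoxymethoxy)-1-benzofuran-2-yl]methoxy}dimethylsilane
Conditions: Pd(PPh3)4 (5 mol%), K2CO3 (3 equiv), MeCN, 70 °C
Reagents that add atoms: none
Why: Zerovalent palladium inserts into the C–I bond of 17, and the arylpalladium iodide binds the alkyne of the phenoxide of 12 as a π-acid; the phenoxide oxygen then attacks the silyloxymethyl-bearing alkyne carbon anti to palladium, closing ring B in a 5-endo-dig mode (O1–C2), and the 3-benzofuranyl(aryl)palladium gives the C3–ring C bond by reductive elimination. The closest known reaction is the Cacchi-type oxypalladation–reductive elimination of ortho-alkynylphenols with aryl halides to 2,3-disubstituted benzofurans. No stereocentre is formed, since the product is a planar heteroarene and neither biaryl axis is hindered enough to be configurationally stable. Selectivity for C–I over the three C–Cl bonds is secured by the triphenylphosphine catalyst, which does not insert into unactivated aryl chlorides at this temperature. The arylative path must outrun plain cycloisomerisation to the 3-unsubstituted benzofuran, which the fast oxidative addition of the unhindered iodide (used in slight excess), the mild carbonate base in dry acetonitrile and the absence of copper should ensure. Regiochemistry is fixed by geometry, because the ortho oxygen can reach only the distal alkyne carbon.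

Step 12
Reactants: 18 the benzofuran silyl ether from step 11
Product: 19 tert-butyl{[(2R,3S)-4-chloro-3-[5'-chloro-2',6-bis(methoxymethoxy)biphenyl-3-yl]-6-(4-chlorophenoxy)-7-(methoxymethoxy)-2,3-dihydro-1-benzofuran-2-yl]methoxy}dimethylsilane (cis)
Conditions: H2 (100 bar), [Ir(cod)(L*)][B(3,5-(CF3)2C6H3)4] (5 mol%), CH2Cl2, 50 °C; L* = one antipode of 7-(di-tert-butylphosphinooxy)-2-phenyl-6,7-dihydro-5H-cyclopenta[b]pyridine (see remark)
Reagents that add atoms: none
Why: Proposed new method: the closest known reaction is the iridium N,P-catalysed asymmetric hydrogenation of 2- or 3-monosubstituted benzofurans and of tetrasubstituted alkenes, which has not been shown for a 2,3-disubstituted 3-arylbenzofuran. The enol-ether-like C2=C3 bond should bind η2 to the cationic trivalent iridium dihydride, and migratory insertion followed by C–H reductive elimination delivers both hydrogens to the same face, so the C2 and C3 hydrogens are necessarily cis. The chiral pocket (tert-butyl groups on phosphorus, phenyl on the pyridine) should select the C2-Si/C3-Re face and so set (2R,3S) in one event, while aryl chlorides, MOM ethers and the silyl ether are inert to this catalyst in dry CH2Cl2.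

Step 13
Reactants: 19 the (2R,3S)-dihydrobenzofuran trichloride from step 12
Product: 20 tert-butyl{[(2R,3S)-4-allyl-3-[5'-allyl-2',6-bis(methoxymethoxy)biphenyl-3-yl]-6-(4-allylphenoxy)-7-(methoxymethoxy)-2,3-dihydro-1-benzofuran-2-yl]methoxy}dimethylsilane
Conditions: allylSnBu3 (4.5 equiv), Pd[P(t-Bu)3]2 (10 mol%), CsF, 1,4-dioxane, 100 °C
Reagents that add atoms: allyltributylstannane, C=CC[Sn](CCCC)(CCCC)CCCC
Why: Stille coupling under fluoride activation with the tri-tert-butylphosphine catalyst is established for electron-rich and ortho-substituted aryl chlorides and should exchange all three chlorines for allyl without touching the two stereocentres, which see neither strong base nor acid.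

Step 14
Reactants: 20 the triallyl compound from step 13
Product: 21 Magnolignan H, (2R,3S)-4-allyl-3-(5'-allyl-2',6-dihydroxybiphenyl-3-yl)-6-(4-allylphenoxy)-2-(hydroxymethyl)-2,3-dihydro-1-benzofuran-7-ol
Conditions: HCl (3 M aq), MeOH/THF, 45 °C
Reagents that add atoms: none
Why: Acid-catalysed acetal cleavage of the four MOM ethers and methanolysis of the silyl ether should free all five hydroxyls, while the allyl arenes survive and C2, which is not benzylic, cannot ionise, so the cis centres are kept.

## Compound list

1 | 3-bromo-5-chloro-2-hydroxybenzaldehyde | O=Cc1cc(Cl)cc(Br)c1O | starting material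
2 | 3-bromo-5-chloro-2-(methoxymethoxy)benzaldehyde | O=Cc1cc(Cl)cc(Br)c1OCOC | intermediate
3 | 4-chlorophenol | Oc1ccc(Cl)cc1 | starting material
4 | 5-chloro-3-(4-chlorophenoxy)-2-(methoxymethoxy)benzaldehyde | O=Cc1cc(Cl)cc(Oc2ccc(Cl)cc2)c1OCOC | intermediate
5 | 5-chloro-3-(4-chlorophenoxy)-2-(methoxymethoxy)phenyl formate (not isolated) | O=COc1cc(Cl)cc(Oc2ccc(Cl)cc2)c1OCOC | intermediate
6 | 5-chloro-3-(4-chlorophenoxy)-2-(methoxymethoxy)phenol | Oc1cc(Cl)cc(Oc2ccc(Cl)cc2)c1OCOC | intermediate
7 | tert-butyl 5-chloro-3-(4-chlorophenoxy)-2-(methoxymethoxy)phenyl carbonate | CC(C)(C)OC(=O)Oc1cc(Cl)cc(Oc2ccc(Cl)cc2)c1OCOC | intermediate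
8 | [2-(tert-butoxycarbonyloxy)-6-chloro-4-(4-chlorophenoxy)-3-(methoxymethoxy)phenyl]magnesium chloride (not isolated) | CC(C)(C)OC(=O)Oc1c([Mg]Cl)c(Cl)cc(Oc2ccc(Cl)cc2)c1OCOC | intermediate
9 | tert-butyl 3-chloro-5-(4-chlorophenoxy)-2-iodo-6-(methoxymethoxy)phenyl carbonate | CC(C)(C)OC(=O)Oc1c(I)c(Cl)cc(Oc2ccc(Cl)cc2)c1OCOC | intermediate
10 | tert-butyldimethyl(prop-2-yn-1-yloxy)silane | C#CCO[Si](C)(C)C(C)(C)C | starting material
11 | tert-butyl 2-[3-(tert-butyldimethylsilyloxy)prop-1-yn-1-yl]-3-chloro-5-(4-chlorophenoxy)-6-(methoxymethoxy)phenyl carbonate | CC(C)(C)OC(=O)Oc1c(C#CCO[Si](C)(C)C(C)(C)C)c(Cl)cc(Oc2ccc(Cl)cc2)c1OCOC | intermediate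
12 | 2-[3-(tert-butyldimethylsilyloxy)prop-1-yn-1-yl]-3-chloro-5-(4-chlorophenoxy)-6-(methoxymethoxy)phenol | Oc1c(C#CCO[Si](C)(C)C(C)(C)C)c(Cl)cc(Oc2ccc(Cl)cc2)c1OCOC | intermediate
13 | 2-bromo-4-chlorophenol | Oc1ccc(Cl)cc1Br | starting material
14 | 2-hydroxyphenylboronic acid | OB(O)c1ccccc1O | starting material
15 | 5-chlorobiphenyl-2,2'-diol | Oc1ccccc1-c1cc(Cl)ccc1O | intermediate
16 | 5-chloro-5'-iodobiphenyl-2,2'-diol | Oc1ccc(I)cc1-c1cc(Cl)ccc1O | intermediate
17 | 5-chloro-5'-iodo-2,2'-bis(methoxymethoxy)biphenyl | COCOc1ccc(I)cc1-c1cc(Cl)ccc1OCOC | intermediate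
18 | tert-butyl{[4-chloro-3-[5'-chloro-2',6-bis(methoxymethoxy)biphenyl-3-yl]-6-(4-chlorophenoxy)-7-(methoxymethoxy)-1-benzofuran-2-yl]methoxy}dimethylsilane | Clc1ccc(Oc2cc(Cl)c3c(c2OCOC)oc(CO[Si](C)(C)C(C)(C)C)c3-c2ccc(OCOC)c(-c3cc(Cl)ccc3OCOC)c2)cc1 | intermediate
19 | tert-butyl{[(2R,3S)-4-chloro-3-[5'-chloro-2',6-bis(methoxymethoxy)biphenyl-3-yl]-6-(4-chlorophenoxy)-7-(methoxymethoxy)-2,3-dihydro-1-benzofuran-2-yl]methoxy}dimethylsilane | Clc1ccc(Oc2cc(Cl)c3c(c2OCOC)O[C@@H](CO[Si](C)(C)C(C)(C)C)[C@H]3c2ccc(OCOC)c(-c3cc(Cl)ccc3OCOC)c2)cc1 | intermediate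
20 | tert-butyl{[(2R,3S)-4-allyl-3-[5'-allyl-2',6-bis(methoxymethoxy)biphenyl-3-yl]-6-(4-allylphenoxy)-7-(methoxymethoxy)-2,3-dihydro-1-benzofuran-2-yl]methoxy}dimethylsilane | C=CCc1ccc(Oc2cc(CC=C)c3c(c2OCOC)O[C@@H](CO[Si](C)(C)C(C)(C)C)[C@H]3c2ccc(OCOC)c(-c3cc(CC=C)ccc3OCOC)c2)cc1 | intermediate
21 | Magnolignan H, (2R,3S)-4-allyl-3-(5'-allyl-2',6-dihydroxybiphenyl-3-yl)-6-(4-allylphenoxy)-2-(hydroxymethyl)-2,3-dihydro-1-benzofuran-7-ol | C=CCc1ccc(Oc2cc(CC=C)c3c(c2O)O[C@@H](CO)[C@H]3c2ccc(O)c(-c3cc(CC=C)ccc3O)c2)cc1 | target

## Step count and risks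

Total step count: 14. Longest linear sequence: 11 steps (steps 1–7 and 11–14, from 3-bromo-5-chloro-2-hydroxybenzaldehyde).

Steps most likely to fail:

1. Step 12 (asymmetric hydrogenation, proposed new method). The hindered, fully substituted C2=C3 bond may resist reduction, the catalyst may discriminate the two faces poorly, or the acidic iridium hydrides may strip MOM or silyl groups. The fallback sets out from 18 and comes back at 19. Compound 18 is hydrogenated heterogeneously (PtO2, H2 at 50 bar, EtOAc, rt to 50 °C), which adds both hydrogens from the catalyst surface to one face and should give the racemic cis-dihydrobenzofuran silyl ether F1; platinum is chosen over palladium to spare the C–Cl bonds. The enantiomers are then separated by preparative chromatography on a cellulose tris(3,5-dimethylphenylcarbamate) phase, and the (2R,3S) enantiomer is 19.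

2. Step 11 (key step). Base- or palladium-mediated cycloisomerisation of 12 to the 3-unsubstituted benzofuran may outrun the arylative pathway, or the hindered 3-benzofuranyl(aryl)palladium may be protonated before reductive elimination. The fallback sets out from 12 and 17 and comes back at 18. Compound 12 is cyclised with I2 and NaHCO3 in MeCN at rt (5-endo-dig iodocyclisation) to tert-butyl{[4-chloro-6-(4-chlorophenoxy)-3-iodo-7-(methoxymethoxy)-1-benzofuran-2-yl]methoxy}dimethylsilane F2. Compound 17 is borylated at the C–I bond (B2pin2, PdCl2(dppf), KOAc, DMSO, 80 °C) to the biaryl pinacol boronate F3. Suzuki coupling of the two (PdCl2(dppf), K3PO4, dioxane/H2O, 80 °C) should give 18.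

3. Step 13 (threefold allylation). Coupling at the hindered C4–Cl bond may stay incomplete, and palladium hydride species may isomerise allyl groups to propenyl groups at 100 °C. The fallback sets out from 19 and comes back at 20, reversing the polarity. The three C–Cl bonds are borylated (B2pin2, Pd2(dba)3, XPhos, KOAc, dioxane, 100 °C) to the tris(pinacol boronate) F4, which is then coupled with allyl bromide (Pd(PPh3)4, K2CO3, THF/H2O, 60 °C) to give 20 at a lower temperature.

## Further compounds

F1 | step 12 | racemic cis-tert-butyl{[4-chloro-3-[5'-chloro-2',6-bis(methoxymethoxy)biphenyl-3-yl]-6-(4-chlorophenoxy)-7-(methoxymethoxy)-2,3-dihydro-1-benzofuran-2-yl]methoxy}dimethylsilane (racemate; relative configuration shown) | Clc1ccc(Oc2cc(Cl)c3c(c2OCOC)O[C@@H](CO[Si](C)(C)C(C)(C)C)[C@H]3c2ccc(OCOC)c(-c3cc(Cl)ccc3OCOC)c2)cc1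
F2 | step 11 | tert-butyl{[4-chloro-6-(4-chlorophenoxy)-3-iodo-7-(methoxymethoxy)-1-benzofuran-2-yl]methoxy}dimethylsilane | Clc1ccc(Oc2cc(Cl)c3c(I)c(CO[Si](C)(C)C(C)(C)C)oc3c2OCOC)cc1
F3 | step 11 | 2-[5'-chloro-2',6-bis(methoxymethoxy)biphenyl-3-yl]-4,4,5,5-tetramethyl-1,3,2-dioxaborolane | COCOc1ccc(B2OC(C)(C)C(C)(C)O2)cc1-c1cc(Cl)ccc1OCOC
F4 | step 13 | tris(pinacol boronate) of 19 (each chlorine replaced by 4,4,5,5-tetramethyl-1,3,2-dioxaborolan-2-yl), (2R,3S) | CC1(C)OB(OC1(C)C)c1ccc(Oc2cc(B3OC(C)(C)C(C)(C)O3)c3c(c2OCOC)O[C@@H](CO[Si](C)(C)C(C)(C)C)[C@H]3c2ccc(OCOC)c(-c3cc(B4OC(C)(C)C(C)(C)O4)ccc3OCOC)c2)cc1
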